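**Plan**

- Retrosynthesis: the three aryl O–Si bonds are cut first, then the C5 prenyl group at ArCH2–CH=CMe2 (back to a C5 ester), then the pyran O1–C2 bond (back to a C4a-prenyl catechol), then ring B at C4a–C5 and C6–C7 (Diels–Alder reaction and aromatisation).
- Enabling feature (chroman numbering): ring B carries vicinal oxygens at C8 (OH) and C8a (ring O). C7–C8–C8a–C4a is therefore a 2,3-dioxygenated diene whose C4a substituent is already the prenyl unit of the pyran. C5–C6 is an alkyne carrying an ester (the future prenyl CH2) and the ring A propyl chain.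
- Fragments: diene 6 from 2,3-butanedione and prenyl bromide. Alkynoate 18 from umbelliferone, which supplies the C3 chain and two differentiated resorcinol oxygens; the 1,1-dimethylallyl group comes from an aromatic Claisen rearrangement, the C≡C–CO2Me unit from acetylide and methyl chloroformate.
- Forward order: diene (steps 1–3), ring A alkynoate (steps 4–12), ring B by cycloaddition (step 13), pyran ring (step 14), C5 prenyl group (steps 15–18), desilylation (step 19).
- Stereochemistry: Kazinol D has no stereocentre. The only controlled element is the Z enol ether geometry of 6, needed for s-cis reactivity and erased on aromatisation.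

Key step: step 13

Assumption: in step 2 the anion of 2 is taken to be alkylated at the acetyl methyl group; alkylation at the other methyl group would give the same dione 5 after hydrolysis, because the parent dione is symmetrical.

Abbreviation used in names: Ar = 4-(tert-butyldimethylsilyloxy)-5-(2-methylbut-3-en-2-yl)-2-(triisopropylsilyloxy)phenyl (protected ring A).

**Route**

Step 1
Reactants: 1 2,3-butanedione
Product: 2 (3E)-3-(2,2-dimethylhydrazinylidene)butan-2-one
Conditions: Me2NNH2 (0.7 equiv relative to 1), Et2O, MgSO4, 0 °C to rt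
Reagents that add atoms: 1,1-dimethylhydrazine, CN(C)N
Why: Hydrazone condensation should stop at the mono-adduct because the dione is in excess and the remaining acetyl group is deactivated by conjugation with the C=N–N donor.

Step 2
Reactants: 2 (3E)-3-(2,2-dimethylhydrazinylidene)butan-2-one; 3 1-bromo-3-methylbut-2-ene (prenyl bromide)
Product: 5 7-methyloct-6-ene-2,3-dione, via keto hydrazone 4 (not isolated)
Conditions: LiN(i-Pr)2 (commercial solution, 1.1 equiv), THF, −78 °C; 3 (1.1 equiv), −78 to 0 °C; then 2 M aq HCl/Et2O, rt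
Reagents that add atoms: 1-bromo-3-methylbut-2-ene (3), CC(C)=CCBr; water, O
Why: Kinetic enolate alkylation (SN2) with a reactive allylic bromide, followed by acid hydrolysis of the dimethylhydrazone, should give the mono-prenylated dione, the hydrazone keeping the second carbonyl from self-condensation during the alkylation.

Step 3
Reactants: 5 7-methyloct-6-ene-2,3-dione
Product: 6 (3Z)-7-methyl-2,3-bis(trimethylsilyloxy)octa-1,3,6-triene
Conditions: Me3SiOSO2CF3 (2.3 equiv), Et3N (3 equiv), Et2O, 0 °C to rt; Kugelrohr distillation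
Reagents that add atoms: trimethylsilyl trifluoromethanesulfonate, C[Si](C)(C)OS(=O)(=O)C(F)(F)F
Why: Double soft enolisation and O-silylation (silyl enol ether formation, as known for 2,3-butanedione) has only one enolisable side per carbonyl, and the equilibrating amine/triflate medium should favour the Z enol ether with the alkyl chain anti to the bulky vinyl ether unit.

Step 4
Reactants: 7 umbelliferone
Product: 8 7-hydroxy-3,4-dihydro-2H-chromen-2-one
Conditions: H2 (1 atm), Pd/C (10 wt%), AcOH, 50 °C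
Reagents that add atoms: none
Why: Heterogeneous catalytic hydrogenation should saturate the conjugated C3–C4 double bond of the coumarin and leave the arene and the lactone untouched.

Step 5
Reactants: 8 7-hydroxy-3,4-dihydro-2H-chromen-2-one; 3 1-bromo-3-methylbut-2-ene
Product: 9 7-[(3-methylbut-2-en-1-yl)oxy]-3,4-dihydro-2H-chromen-2-one
Conditions: 3 (1.2 equiv), K2CO3 (1.5 equiv), dry acetone, rt
Reagents that add atoms: 1-bromo-3-methylbut-2-ene (3), CC(C)=CCBr
Why: Williamson etherification can only hit the free phenol, since the lactone masks the second ring A oxygen and so differentiates the two resorcinol oxygens without a protecting-group step.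

Step 6
Reactants: 9 7-[(3-methylbut-2-en-1-yl)oxy]-3,4-dihydro-2H-chromen-2-one
Product: 10 2-(3-hydroxypropyl)-5-[(3-methylbut-2-en-1-yl)oxy]phenol
Conditions: LiAlH4 (1.5 equiv), THF, 0 °C; aq. KNaC4H4O6 work-up
Reagents that add atoms: none
Why: Hydride reduction of the aryl ester (lactone) should give the primary alcohol and free the second phenol, while the allyl aryl ether is inert to LiAlH4.

Step 7
Reactants: 10 2-(3-hydroxypropyl)-5-[(3-methylbut-2-en-1-yl)oxy]phenol
Product: 11 2-(3-bromopropyl)-5-[(3-methylbut-2-en-1-yl)oxy]phenol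
Conditions: CBr4 (1.2 equiv), PPh3 (1.25 equiv), CH2Cl2, 0 °C
Reagents that add atoms: carbon tetrabromide, BrC(Br)(Br)Br
Why: The Appel reaction should convert only the aliphatic alcohol, because an aryloxyphosphonium ion cannot be displaced at sp2 carbon and the base-free medium avoids phenoxide cyclisation to a chroman.

Step 8
Reactants: 11 2-(3-bromopropyl)-5-[(3-methylbut-2-en-1-yl)oxy]phenol
Product: 12 [2-(3-bromopropyl)-5-[(3-methylbut-2-en-1-yl)oxy]phenoxy]tri(propan-2-yl)silane
Conditions: i-Pr3SiOSO2CF3 (1.2 equiv), 2,6-lutidine (1.5 equiv), CH2Cl2, 0 °C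
Reagents that add atoms: triisopropylsilyl trifluoromethanesulfonate, CC(C)[Si](OS(=O)(=O)C(F)(F)F)(C(C)C)C(C)C
Why: Phenol silylation with a silyl triflate and a non-nucleophilic pyridine base is fast and leaves the primary bromide alone, and the bulky base-stable silyl group is chosen to survive the acetylide and to shield the ring position between the two oxygens.

Step 9
Reactants: 12 [2-(3-bromopropyl)-5-[(3-methylbut-2-en-1-yl)oxy]phenoxy]tri(propan-2-yl)silane; 13 lithium acetylide–ethylenediamine complex (LiC≡CH·H2NCH2CH2NH2)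
Product: 14 {5-[(3-methylbut-2-en-1-yl)oxy]-2-(pent-4-yn-1-yl)phenoxy}tri(propan-2-yl)silane
Conditions: 13 (2 equiv), DMSO/THF, 5 °C to rt
Reagents that add atoms: lithium acetylide–ethylenediamine complex (13), [Li+].[C-]#C.NCCN
Why: SN2 alkylation of the acetylide with a primary bromide in a dipolar aprotic medium is standard, and the hindered aryl silyl ether and the allyl aryl ether should tolerate this carbon nucleophile.

Step 10
Reactants: 14 {5-[(3-methylbut-2-en-1-yl)oxy]-2-(pent-4-yn-1-yl)phenoxy}tri(propan-2-yl)silane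
Product: 15 2-(2-methylbut-3-en-2-yl)-4-(pent-4-yn-1-yl)-5-[tri(propan-2-yl)silyloxy]phenol
Conditions: PhNEt2, 190 °C, argon, sealed tube; stopped at full conversion
Reagents that add atoms: none
Why: The aromatic Claisen rearrangement ([3,3]-sigmatropic shift, then tautomerisation) delivers the allyl unit with inversion as the 1,1-dimethylallyl group, and migration to the position para to the silyloxy donor is favoured electronically while the site between the two oxygens is blocked by the bulky silyl ether.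

Step 11
Reactants: 15 2-(2-methylbut-3-en-2-yl)-4-(pent-4-yn-1-yl)-5-[tri(propan-2-yl)silyloxy]phenol
Product: 16 tert-butyl(dimethyl){2-(2-methylbut-3-en-2-yl)-4-(pent-4-yn-1-yl)-5-[tri(propan-2-yl)silyloxy]phenoxy}silane
Conditions: t-BuMe2SiOSO2CF3 (1.3 equiv), 2,6-lutidine (2 equiv), CH2Cl2, 0 °C to rt
Reagents that add atoms: tert-butyldimethylsilyl trifluoromethanesulfonate, CC(C)(C)[Si](C)(C)OS(=O)(=O)C(F)(F)F
Why: A silyl triflate silylates even a phenol flanked by a quaternary carbon, and capping this hydroxyl also removes the proton needed for abnormal Claisen or dihydrobenzofuran side reactions.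

Step 12
Reactants: 16 tert-butyl(dimethyl){2-(2-methylbut-3-en-2-yl)-4-(pent-4-yn-1-yl)-5-[tri(propan-2-yl)silyloxy]phenoxy}silane; 17 methyl chloroformate
Product: 18 methyl 6-Ar-hex-2-ynoate
Conditions: n-BuLi (1.05 equiv), THF, −78 °C; 17 (1.5 equiv), −78 to 0 °C
Reagents that add atoms: methyl chloroformate (17), COC(=O)Cl
Why: Deprotonation of the terminal alkyne and C-acylation of the alkynide with a chloroformate is the standard route to 2-alkynoates, and aryl silyl ethers are stable to the alkynide at low temperature.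

Step 13
Reactants: 6 (3Z)-7-methyl-2,3-bis(trimethylsilyloxy)octa-1,3,6-triene; 18 methyl 6-Ar-hex-2-ynoate
Product: 20 methyl 6-(3-Ar-propyl)-2-(3-methylbut-2-en-1-yl)-3,4-bis(trimethylsilyloxy)benzoate, via cyclohexadiene cycloadduct 19 (not isolated)
Conditions: 6 (2 equiv), toluene, BHT (0.05 equiv), sealed tube, 130 °C; surplus 6 distilled off (0.1 mbar); DDQ (1.1 equiv), toluene, 0 °C to rt
Reagents that add atoms: none
Why: In a thermal normal-electron-demand Diels–Alder reaction the HOMO of the electron-rich diene 6 and the LUMO of the alkynoate 18 combine in a concerted, asynchronous [4+2] cycloaddition that forms C4a–C5 and C6–C7 and gives the 1,2-bis(silyloxy)cyclohexa-1,4-diene 19, which DDQ dehydrogenates by hydride abstraction from a doubly allylic C–H and proton loss. The closest known reaction type is the cycloaddition of 2,3-bis(trimethylsilyloxy)buta-1,3-dienes with acetylenic esters followed by dehydrogenation of the adducts to catechol bis(silyl ethers). Ring B closes by intermolecular [4+2] cycloaddition, the diene supplying C7, C8, C8a and C4a and the alkyne supplying C5 and C6. The only new stereocentre is the prenyl-bearing sp3 carbon of 19, formed as a racemate and erased on aromatisation, so no stereocontrol is needed. The step needs the "ortho" regiochemistry (unsubstituted terminus to the chain-bearing β-carbon, prenyl-bearing terminus to the ester-bearing carbon): the two silyloxy groups oppose each other, so the alkyl substituent, which raises the HOMO coefficient at the remote terminus, and the β-polarisation of the ynoate should decide, while the Z geometry keeps the prenyl chain outside in the s-cis conformer so that the diene can react at all. Chemoselectivity in the oxidation rests on the much faster dehydrogenation of a cyclohexa-1,4-diene than of isolated allylic or benzylic positions, with only a slight excess of DDQ after the surplus diene has been removed.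

Step 14
Reactants: 20 methyl 6-(3-Ar-propyl)-2-(3-methylbut-2-en-1-yl)-3,4-bis(trimethylsilyloxy)benzoate
Product: 22 methyl 6-(3-Ar-propyl)-8-hydroxy-2,2-dimethyl-3,4-dihydro-2H-chromene-5-carboxylate, via catechol 21 (not isolated)
Conditions: p-TsOH·H2O (0.1 equiv), MeOH/CH2Cl2, 0 °C; solvent exchanged for toluene, p-TsOH·H2O (0.2 equiv), 60 °C
Reagents that add atoms: none
Why: Acid methanolysis removes the two labile aryl trimethylsilyl ethers, and acid-catalysed Markovnikov hydroalkoxylation (6-endo attack of the C8a hydroxyl on the tertiary prenyl cation) then closes the pyran, because C8a–OH is the only hydroxyl ortho to the prenyl group, the ring A vinyl group is too weakly basic to be protonated, and the bulky aryl silyl ethers resist dilute acid.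

Step 15
Reactants: 22 methyl 6-(3-Ar-propyl)-8-hydroxy-2,2-dimethyl-3,4-dihydro-2H-chromene-5-carboxylate
Product: 23 methyl 6-(3-Ar-propyl)-8-(tert-butyldimethylsilyloxy)-2,2-dimethyl-3,4-dihydro-2H-chromene-5-carboxylate
Conditions: t-BuMe2SiCl (1.5 equiv), imidazole (3 equiv), DMF, rt
Reagents that add atoms: tert-butyldimethylsilyl chloride, CC(C)(C)[Si](C)(C)Cl
Why: Standard imidazole-mediated silylation caps the unhindered C8 phenol, which is para to C5 and would otherwise turn the later benzylic bromide into a quinone methide.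

Step 16
Reactants: 23 methyl 6-(3-Ar-propyl)-8-(tert-butyldimethylsilyloxy)-2,2-dimethyl-3,4-dihydro-2H-chromene-5-carboxylate
Product: 24 [6-(3-Ar-propyl)-8-(tert-butyldimethylsilyloxy)-2,2-dimethyl-3,4-dihydro-2H-chromen-5-yl]methanol
Conditions: i-Bu2AlH (3 equiv), CH2Cl2, −78 to 0 °C; aq. KNaC4H4O6 work-up
Reagents that add atoms: none
Why: Hydride reduction with i-Bu2AlH takes the di-ortho-substituted benzoate to the benzylic alcohol and is compatible with aryl silyl ethers and isolated alkenes.

Step 17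
Reactants: 24 [6-(3-Ar-propyl)-8-(tert-butyldimethylsilyloxy)-2,2-dimethyl-3,4-dihydro-2H-chromen-5-yl]methanol
Product: 25 5-(bromomethyl)-6-(3-Ar-propyl)-8-(tert-butyldimethylsilyloxy)-2,2-dimethyl-3,4-dihydro-2H-chromene
Conditions: CBr4 (1.3 equiv), PPh3 (1.3 equiv), CH2Cl2, −20 to 0 °C; short silica plug, used at once
Reagents that add atoms: carbon tetrabromide, BrC(Br)(Br)Br
Why: The Appel reaction gives the benzylic bromide under neutral conditions that should spare the silyl ethers and the 1,1-dimethylallyl group.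

Step 18
Reactants: 25 5-(bromomethyl)-6-(3-Ar-propyl)-8-(tert-butyldimethylsilyloxy)-2,2-dimethyl-3,4-dihydro-2H-chromene; 26 (2-methylprop-1-en-1-yl)magnesium bromide
Product: 27 6-(3-Ar-propyl)-8-(tert-butyldimethylsilyloxy)-2,2-dimethyl-5-(3-methylbut-2-en-1-yl)-3,4-dihydro-2H-chromene
Conditions: Me2C=CHMgBr (3 equiv), CuI (0.1 equiv), THF, −40 to 0 °C
Reagents that add atoms: (2-methylprop-1-en-1-yl)magnesium bromide (26), CC(C)=C[Mg]Br
Why: Copper-catalysed cross-coupling of a benzylic bromide with an alkenylmagnesium halide is an established way to make prenylarenes, and alkenyl transfer fixes the position of the trisubstituted double bond.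

Step 19
Reactants: 27 6-(3-Ar-propyl)-8-(tert-butyldimethylsilyloxy)-2,2-dimethyl-5-(3-methylbut-2-en-1-yl)-3,4-dihydro-2H-chromene
Product: 28 Kazinol D
Conditions: Bu4NF (3.5 equiv), AcOH (3.5 equiv), THF, 0 °C to rt, argon
Reagents that add atoms: none
Why: Buffered fluoride cleaves all three aryl silyl ethers without acid, so the prenyl group, the 1,1-dimethylallyl group next to a phenol and the chroman should survive.

**Compound list**

1 | 2,3-butanedione | CC(=O)C(C)=O | starting material
2 | (3E)-3-(2,2-dimethylhydrazinylidene)butan-2-one | CC(=O)/C(C)=N/N(C)C | intermediate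
3 | 1-bromo-3-methylbut-2-ene (prenyl bromide) | CC(C)=CCBr | starting material
4 | (2E)-2-(2,2-dimethylhydrazinylidene)-7-methyloct-6-en-3-one | CC(C)=CCCC(=O)/C(C)=N/N(C)C | intermediate (not isolated)
5 | 7-methyloct-6-ene-2,3-dione | CC(=O)C(=O)CCC=C(C)C | intermediate
6 | (3Z)-7-methyl-2,3-bis(trimethylsilyloxy)octa-1,3,6-triene | C=C(O[Si](C)(C)C)/C(O[Si](C)(C)C)=C/CC=C(C)C | intermediate
7 | umbelliferone (7-hydroxy-2H-chromen-2-one) | O=c1ccc2ccc(O)cc2o1 | starting material
8 | 7-hydroxy-3,4-dihydro-2H-chromen-2-one | O=C1CCc2ccc(O)cc2O1 | intermediate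
9 | 7-[(3-methylbut-2-en-1-yl)oxy]-3,4-dihydro-2H-chromen-2-one | O=C1CCc2ccc(OCC=C(C)C)cc2O1 | intermediate
10 | 2-(3-hydroxypropyl)-5-[(3-methylbut-2-en-1-yl)oxy]phenol | OCCCc1ccc(OCC=C(C)C)cc1O | intermediate
11 | 2-(3-bromopropyl)-5-[(3-methylbut-2-en-1-yl)oxy]phenol | BrCCCc1ccc(OCC=C(C)C)cc1O | intermediate
12 | [2-(3-bromopropyl)-5-[(3-methylbut-2-en-1-yl)oxy]phenoxy]tri(propan-2-yl)silane | BrCCCc1ccc(OCC=C(C)C)cc1O[Si](C(C)C)(C(C)C)C(C)C | intermediate
13 | lithium acetylide–ethylenediamine complex (LiC≡CH·H2NCH2CH2NH2) | [Li+].[C-]#C.NCCN | starting material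
14 | {5-[(3-methylbut-2-en-1-yl)oxy]-2-(pent-4-yn-1-yl)phenoxy}tri(propan-2-yl)silane | C#CCCCc1ccc(OCC=C(C)C)cc1O[Si](C(C)C)(C(C)C)C(C)C | intermediate
15 | 2-(2-methylbut-3-en-2-yl)-4-(pent-4-yn-1-yl)-5-[tri(propan-2-yl)silyloxy]phenol | C#CCCCc1cc(C(C)(C)C=C)c(O)cc1O[Si](C(C)C)(C(C)C)C(C)C | intermediate
16 | tert-butyl(dimethyl){2-(2-methylbut-3-en-2-yl)-4-(pent-4-yn-1-yl)-5-[tri(propan-2-yl)silyloxy]phenoxy}silane | C#CCCCc1cc(C(C)(C)C=C)c(O[Si](C)(C)C(C)(C)C)cc1O[Si](C(C)C)(C(C)C)C(C)C | intermediate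
17 | methyl chloroformate | COC(=O)Cl | starting material
18 | methyl 6-[4-(tert-butyldimethylsilyloxy)-5-(2-methylbut-3-en-2-yl)-2-(triisopropylsilyloxy)phenyl]hex-2-ynoate | COC(=O)C#CCCCc1cc(C(C)(C)C=C)c(O[Si](C)(C)C(C)(C)C)cc1O[Si](C(C)C)(C(C)C)C(C)C | intermediate
19 | methyl 2-(3-Ar-propyl)-6-(3-methylbut-2-en-1-yl)-4,5-bis(trimethylsilyloxy)cyclohexa-1,4-diene-1-carboxylate (racemic) | COC(=O)C1=C(CCCc2cc(C(C)(C)C=C)c(O[Si](C)(C)C(C)(C)C)cc2O[Si](C(C)C)(C(C)C)C(C)C)CC(O[Si](C)(C)C)=C(O[Si](C)(C)C)C1CC=C(C)C | intermediate (not isolated)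
20 | methyl 6-(3-Ar-propyl)-2-(3-methylbut-2-en-1-yl)-3,4-bis(trimethylsilyloxy)benzoate | COC(=O)c1c(CCCc2cc(C(C)(C)C=C)c(O[Si](C)(C)C(C)(C)C)cc2O[Si](C(C)C)(C(C)C)C(C)C)cc(O[Si](C)(C)C)c(O[Si](C)(C)C)c1CC=C(C)C | intermediate
21 | methyl 6-(3-Ar-propyl)-3,4-dihydroxy-2-(3-methylbut-2-en-1-yl)benzoate | COC(=O)c1c(CCCc2cc(C(C)(C)C=C)c(O[Si](C)(C)C(C)(C)C)cc2O[Si](C(C)C)(C(C)C)C(C)C)cc(O)c(O)c1CC=C(C)C | intermediate (not isolated)
22 | methyl 6-(3-Ar-propyl)-8-hydroxy-2,2-dimethyl-3,4-dihydro-2H-chromene-5-carboxylate | COC(=O)c1c(CCCc2cc(C(C)(C)C=C)c(O[Si](C)(C)C(C)(C)C)cc2O[Si](C(C)C)(C(C)C)C(C)C)cc(O)c2OC(C)(C)CCc12 | intermediate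
23 | methyl 6-(3-Ar-propyl)-8-(tert-butyldimethylsilyloxy)-2,2-dimethyl-3,4-dihydro-2H-chromene-5-carboxylate | COC(=O)c1c(CCCc2cc(C(C)(C)C=C)c(O[Si](C)(C)C(C)(C)C)cc2O[Si](C(C)C)(C(C)C)C(C)C)cc(O[Si](C)(C)C(C)(C)C)c2OC(C)(C)CCc12 | intermediate
24 | [6-(3-Ar-propyl)-8-(tert-butyldimethylsilyloxy)-2,2-dimethyl-3,4-dihydro-2H-chromen-5-yl]methanol | OCc1c(CCCc2cc(C(C)(C)C=C)c(O[Si](C)(C)C(C)(C)C)cc2O[Si](C(C)C)(C(C)C)C(C)C)cc(O[Si](C)(C)C(C)(C)C)c2OC(C)(C)CCc12 | intermediate
25 | 5-(bromomethyl)-6-(3-Ar-propyl)-8-(tert-butyldimethylsilyloxy)-2,2-dimethyl-3,4-dihydro-2H-chromene | BrCc1c(CCCc2cc(C(C)(C)C=C)c(O[Si](C)(C)C(C)(C)C)cc2O[Si](C(C)C)(C(C)C)C(C)C)cc(O[Si](C)(C)C(C)(C)C)c2OC(C)(C)CCc12 | intermediate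
26 | (2-methylprop-1-en-1-yl)magnesium bromide (Me2C=CHMgBr) | CC(C)=C[Mg]Br | starting material
27 | 6-(3-Ar-propyl)-8-(tert-butyldimethylsilyloxy)-2,2-dimethyl-5-(3-methylbut-2-en-1-yl)-3,4-dihydro-2H-chromene (tris-silyl ether of Kazinol D) | CC(C)=CCc1c(CCCc2cc(C(C)(C)C=C)c(O[Si](C)(C)C(C)(C)C)cc2O[Si](C(C)C)(C(C)C)C(C)C)cc(O[Si](C)(C)C(C)(C)C)c2OC(C)(C)CCc12 | intermediate
28 | Kazinol D, 4-{3-[8-hydroxy-2,2-dimethyl-5-(3-methylbut-2-en-1-yl)-3,4-dihydro-2H-chromen-6-yl]propyl}-6-(2-methylbut-3-en-2-yl)benzene-1,3-diol | C=CC(C)(C)c1cc(CCCc2cc(O)c3c(c2CC=C(C)C)CCC(C)(C)O3)c(O)cc1O | target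

**Step count and risks**

Total step count: 19. Longest linear sequence: 16 steps (steps 4–12, then 13–19); the diene branch (steps 1–3) joins at step 13.

Steps most likely to fail:

1. Step 13. The β-alkyl ynoate may add so slowly that the diene desilylates or oligomerises at the temperature required, and regiocontrol may erode under forcing conditions. The fallback raises dienophile reactivity by moving to the aldehyde oxidation level. It sets out from 16 and comes back at 24.
   - Deprotonation of 16 with n-BuLi (THF, −78 °C), formylation with DMF and inverse quench into aqueous KH2PO4 should give 6-Ar-hex-2-ynal F1.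
   - Cycloaddition of F1 with 6 in toluene at 60–80 °C should give the cyclohexadiene carbaldehyde F2 (not isolated), which DDQ dehydrogenates to the 3,4-bis(trimethylsilyloxy)benzaldehyde F3.
   - The two-stage acid treatment of step 14 should pass through the catechol aldehyde F4 (not isolated) to the chroman-5-carbaldehyde F5; the aldehyde is deactivated by the para hydroxyl and twisted by its two ortho substituents, which should hold back carbonyl–ene side reactions.
   - t-BuMe2SiCl/imidazole in DMF gives the silyl ether F6, and NaBH4 (THF/MeOH, 0 °C) reduces it to 24.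

2. Step 18. The electron-rich, doubly ortho-substituted benzylic bromide may ionise before alkenyl transfer, leading to homocoupling, reduction, or loss of the para silyl group through a quinone methide. The fallback builds the double bond by olefination instead of the CH2–CH bond by substitution. It sets out from 24, avoids 25 and comes back at 27.
   - MnO2 in CH2Cl2 oxidises 24 to the aldehyde F6.
   - Wittig reaction with Ph3P=CHOMe (from [Ph3PCH2OMe]Cl and KN(SiMe3)2, THF, 0 °C) gives the enol ether F7 as an E/Z mixture.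
   - Brief hydrolysis (HCO2H/H2O/THF, rt) gives the arylacetaldehyde F8.
   - A second Wittig reaction with Ph3P=CMe2 (from [Ph3PCHMe2]I and n-BuLi, THF, −78 to 0 °C) installs the trisubstituted alkene and gives 27.

3. Step 2. Proton transfer between product and enolate (polyalkylation), aldol self-condensation of the keto hydrazone anion or N-quaternisation may compete, and the hydrazone may hydrolyse incompletely. The fallback masks one carbonyl as a ketal instead. It sets out from 3 and comes back at 5.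
   - Commercial 3,3-dimethoxybutan-2-one (CC(=O)C(C)(OC)OC) is deprotonated at its only enolisable position with LiN(i-Pr)2 (THF, −78 °C) and alkylated with 3 to give 2,2-dimethoxy-7-methyloct-6-en-3-one F9.
   - Hydrolysis of the α-keto ketal (aqueous CF3CO2H/CH2Cl2, 0 °C) gives 5.

**Further compounds**

F1 | step 13 | 6-[4-(tert-butyldimethylsilyloxy)-5-(2-methylbut-3-en-2-yl)-2-(triisopropylsilyloxy)phenyl]hex-2-ynal | O=CC#CCCCc1cc(C(C)(C)C=C)c(O[Si](C)(C)C(C)(C)C)cc1O[Si](C(C)C)(C(C)C)C(C)C
F2 | step 13 | 2-(3-Ar-propyl)-6-(3-methylbut-2-en-1-yl)-4,5-bis(trimethylsilyloxy)cyclohexa-1,4-diene-1-carbaldehyde (racemic, not isolated) | O=CC1=C(CCCc2cc(C(C)(C)C=C)c(O[Si](C)(C)C(C)(C)C)cc2O[Si](C(C)C)(C(C)C)C(C)C)CC(O[Si](C)(C)C)=C(O[Si](C)(C)C)C1CC=C(C)C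
F3 | step 13 | 6-(3-Ar-propyl)-2-(3-methylbut-2-en-1-yl)-3,4-bis(trimethylsilyloxy)benzaldehyde | O=Cc1c(CCCc2cc(C(C)(C)C=C)c(O[Si](C)(C)C(C)(C)C)cc2O[Si](C(C)C)(C(C)C)C(C)C)cc(O[Si](C)(C)C)c(O[Si](C)(C)C)c1CC=C(C)C
F4 | step 13 | 6-(3-Ar-propyl)-3,4-dihydroxy-2-(3-methylbut-2-en-1-yl)benzaldehyde (not isolated) | O=Cc1c(CCCc2cc(C(C)(C)C=C)c(O[Si](C)(C)C(C)(C)C)cc2O[Si](C(C)C)(C(C)C)C(C)C)cc(O)c(O)c1CC=C(C)C
F5 | step 13 | 6-(3-Ar-propyl)-8-hydroxy-2,2-dimethyl-3,4-dihydro-2H-chromene-5-carbaldehyde | O=Cc1c(CCCc2cc(C(C)(C)C=C)c(O[Si](C)(C)C(C)(C)C)cc2O[Si](C(C)C)(C(C)C)C(C)C)cc(O)c2OC(C)(C)CCc12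
F6 | step 13 | 6-(3-Ar-propyl)-8-(tert-butyldimethylsilyloxy)-2,2-dimethyl-3,4-dihydro-2H-chromene-5-carbaldehyde | O=Cc1c(CCCc2cc(C(C)(C)C=C)c(O[Si](C)(C)C(C)(C)C)cc2O[Si](C(C)C)(C(C)C)C(C)C)cc(O[Si](C)(C)C(C)(C)C)c2OC(C)(C)CCc12
F7 | step 18 | 6-(3-Ar-propyl)-8-(tert-butyldimethylsilyloxy)-5-(2-methoxyethenyl)-2,2-dimethyl-3,4-dihydro-2H-chromene (E/Z mixture) | COC=Cc1c(CCCc2cc(C(C)(C)C=C)c(O[Si](C)(C)C(C)(C)C)cc2O[Si](C(C)C)(C(C)C)C(C)C)cc(O[Si](C)(C)C(C)(C)C)c2OC(C)(C)CCc12
F8 | step 18 | 2-[6-(3-Ar-propyl)-8-(tert-butyldimethylsilyloxy)-2,2-dimethyl-3,4-dihydro-2H-chromen-5-yl]acetaldehyde | O=CCc1c(CCCc2cc(C(C)(C)C=C)c(O[Si](C)(C)C(C)(C)C)cc2O[Si](C(C)C)(C(C)C)C(C)C)cc(O[Si](C)(C)C(C)(C)C)c2OC(C)(C)CCc12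
F9 | step 2 | 2,2-dimethoxy-7-methyloct-6-en-3-one | CC(C)=CCCC(=O)C(C)(OC)OC
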